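A nucleophile spent one for one cannot make this flask slow down the way it does.

- green: electrophile 19 mM; nucleophile 1.05 equiv; free base 1.1 equiv; the very flask that is asked about, followed so far
- flask: electrophile 19 mM; nucleophile 1.05 equiv; free base 1.10 equiv; time 10 d

green run (percent of the electrophile charged)

| time / d | electrophile / % | target / % |
|---|---|---|
| 0.500 | 60.6 | 27.3 |
| 1.25 | 44.1 | 31.7 |
| 2.50 | 33.9 | 24.7 |
| 4.00 | 29.8 | 19.1 |

(each reading ± 1 percentage point)

- percent here means electrophile units held: one homo dimer counts as two
- steps thought possible: 2 electrophile -> homo dimer; target <-> isomer of the product; acid set free + free base <-> salt of the base; electrophile + nucleophile -> acid set free + target; nucleophile + acid set free <-> protonated nucleophile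
- the earlier runs do not show how much of nucleophile is bound; that part of a forecast is a guess

- part of the electrophile that has reacted at 10 d
- share of the unused nucleophile that is free and not bound as protonated nucleophile, at 10 d

Electrophile and nucleophile couple to target and set acid free. Target can turn into its isomer, two electrophile can form homo dimer, and the acid can go to the nucleophile or to the free base.

Watch the reciprocal of the electrophile's remaining fraction. Under coupling it climbs at a rate constant times nucleophile over electrophile, and one-for-one spending from an excess of nucleophile cannot shrink that ratio, while dimer merely adds to the climb. Yet the green run climbs 1.30 d⁻¹ up to its first reading and 0.271 d⁻¹ between its last two. So put that first answer back: suppose the freed acid binds a second nucleophile, and each coupling costs two. Then the nucleophile, though charged in excess, becomes the limiting reagent, and coupling slows near 52.5% of the electrophile charged: the two-for-one ceiling, half the nucleophile charge. Acid that reaches the free base lifts it.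

Go round once more, as my own reckoning. Carrying the late climb on to 10 d leaves 20.1% of the electrophile, so about 79.9% has reacted. The first climb gives a constant near 1.24 d⁻¹, so, counting the whole late climb as coupling, free nucleophile comes to roughly 4.39% of the electrophile charged. Against an unused amount near the ceiling, that is a free share of 8.36%, still a guess.

The forecast says 79% and 20%, differing from mine on the free share: “Perhaps a fifth is free, which is a rough guess.”

The flask gives 83.3% reacted and 7.76% free.

    2 electrophile → homo dimer (k = 6.75 × 10⁻⁵ M⁻¹ s⁻¹)
    target ⇌ isomer of the product (K = 2.44, k = 5.41 × 10⁻⁶ s⁻¹)
    acid set free + free base ⇌ salt of the base (K = 1.58 × 10⁶ M⁻¹, k = 0.00511 M⁻¹ s⁻¹)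
    electrophile + nucleophile → acid set free + target (k = 7.40 × 10⁻⁴ M⁻¹ s⁻¹)
    nucleophile + acid set free ⇌ protonated nucleophile, settled at all times (K = 3.20 × 10⁵ M⁻¹)

In the flask, half of the coupling's turnover up to 10 d is done by 0.422 d, and at 10.0 d coupling still uses electrophile 1.2 times as fast as dimer formation. Target plus isomer then stand at 58.2%, above the ceiling of 52.5%, beside 2.83 mM of salt of the base. A second flask with 0.260 equiv of nucleophile has a ceiling of 13.0%, and at 10.0 d it holds 17.5% of target plus isomer beside 1.94 mM of salt of the base.

The earlier runs and the new flask were computed with constants of no real substance; the scatter is artificial.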